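The constants used here stand for no real mixture; the run is a simulation.

Start from the constants, 0.33 M⁻¹ min⁻¹ against 0.031 M⁻¹ min⁻¹, and ask what they make of these four recipes.

    substrate + coupling partner → target + released group (k1 = 0.031 M⁻¹ min⁻¹)
    2 substrate → homo dimer (k2 = 0.33 M⁻¹ min⁻¹)
    coupling partner → decomposed reagent (k3 = 0.010 min⁻¹)

| flask | substrate | coupling partner | time | remark |
|---|---|---|---|---|
| amber | 0.050 M | 0.250 M (fed, over 50 min) | 1.0 h | all else is in the flask from the start; the feed brings no volume worth counting |
| green | 0.050 M (in portions, 2, over 50 min) | 0.250 M | 1.0 h | first portion at the start, last at 50 min |
| grey | 0.050 M | 0.250 M | 1.0 h | everything together at the start |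
| teal | 0.050 M (fed, over 50 min) | 0.250 M | 1.0 h | all else is in the flask from the start; the feed brings no volume worth counting |

- in percentages every species weighs as the substrate in it: one homo dimer counts as two
- a doubled species enters its step squared and goes two at a time
- run time (amber): 1.0 h

* the flask that comes out highest in amount of homo dimer, in percent of the substrate charged; "all alike" if 1.5 percentage points covers them all (amber / green / grey / teal / all alike)
* amount of homo dimer at the end, in percent of the substrate charged, amber
* amount of homo dimer at the end, in percent of the substrate charged, green
* amount of homo dimer at the end, in percent of the substrate charged, grey
* amount of homo dimer at the end, in percent of the substrate charged, teal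

Divide the rate at which substrate goes into homo dimer by the rate at which it goes into target, and time drops out. Let a be the substrate standing as a fraction of its charge and b the coupling partner as a fraction of its own. The ratio is then S·a/b, where S, the selectivity factor at full charge, is twice the dimer constant times the substrate charge over the coupling constant times the partner charge: 4.26.

Now turn the settings by hand. With everything charged at once, as in grey, a/b opens at one, so the first substrate to react goes into homo dimer with a share of 81.0%. Feed the coupling partner instead, as in amber, and b opens near zero, so the ratio opens without bound. Feed the substrate, as in teal, and a opens near zero, so the ratio climbs from nothing. Split the substrate, as in green, and the ratio opens at 2.13, lower than in grey, while the second portion enters 10.0 min before the end.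

You get amber, then grey, then the two metered flasks. There my reckoning stops: the ratio gives the split, not how much has reacted, so teal against green stays open.

The forecast gives 62% for amber, 55% for grey, 38% for teal and 31.5% for green, on the ground that “Feeding the coupling partner (amber) starves the cross-coupling early”.

The simulation gives 62.2% for amber, 55.2% for grey, 38.2% for teal and 31.4% for green, so amber stands highest.

At the end of amber, a is 28% and b is 70%, so S·a/b is 1.73: even then, substrate in amber goes faster into homo dimer than into target, and target stands at 9.48%. Raise the substrate charge of amber to 0.085 M and S becomes 7.24, a factor 1.70 up. Homo dimer over target then ends at 10.4 against 6.56 in amber, with homo dimer at 73.4%.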